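**Retrosynthetic overview**
1. 12 ⇒ 10 + allyl bromide: the last C–C bond closes the C6 quaternary centre by α'-enolate allylation anti to the C4 methoxy group.
2. 10 ⇒ aldehyde 6 + aryl metal from 4-bromoveratrole 7: Felkin–Anh addition sets C7.
3. 6 ⇒ silyl dienol ether 4 + propanal 5: organo-SOMO α-enolation makes the C6–C8 bond and sets C8 under catalyst control.
4. 4 ⇒ (S)-enone 2 ⇒ achiral 4-methoxycyclohexanone 1: a catalytic enantioselective desymmetrizing dehydrogenation (key step) creates C4.
5. Rings: the only carbocycle is carried through from 1; no ring is formed or opened, and the arene enters intact in step 4.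

Assumption: the antipode of the step 1 amine catalyst is the one that gives 2 as the (S) enantiomer; the sense of induction for a 4-methoxy substituent is not predicted here and is checked on 2 before going on.

Step 1
Reactants: 1 4-methoxycyclohexan-1-one
Product: 2 (4S)-4-methoxycyclohex-2-en-1-one
Conditions: IBX (1.2 equiv), tert-leucine-derived chiral primary–tertiary diamine·TfOH (20 mol %), MeCN, 25 °C
Reagents that add atoms: none
Why: Desymmetrizing enamine oxidation (amine-catalysed IBX α,β-dehydrogenation): the chiral enamine is oxidised and eliminated along one of the two enantiotopic CH2–CH2 arms of the achiral ketone, so C4 becomes a stereocentre (S) without any bond being made to it.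

Step 2
Reactants: 2 (4S)-4-methoxycyclohex-2-en-1-one
Product: 4 {[(5S)-5-methoxycyclohexa-1,3-dien-2-yl]oxy}trimethylsilane, via lithium dienolate 3 (not isolated)
Conditions: LDA, THF, −78 °C; TMSCl, −78 → 0 °C
Reagents that add atoms: chlorotrimethylsilane C[Si](C)(C)Cl
Why: Kinetic α'-deprotonation of an enone gives the cross-conjugated lithium dienolate, which is O-silylated; the γ-hydrogen at C4 is not removed at −78 °C, so the stereocentre is untouched.

Step 3
Reactants: 4 {[(5S)-5-methoxycyclohexa-1,3-dien-2-yl]oxy}trimethylsilane; 5 propanal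
Product: 6 (2R)-2-[(1RS,5S)-5-methoxy-2-oxocyclohex-3-en-1-yl]propanal
Conditions: (2S,5S)-5-benzyl-2-tert-butyl-3-methylimidazolidin-4-one·TFA (20 mol %), CAN (2.2 equiv), 2,6-di-tert-butylpyridine, H2O (2 equiv), DME, −20 °C
Reagents that add atoms: none
Why: Organo-SOMO α-enolation of an aldehyde: CAN oxidises the propanal enamine to a radical cation whose Re face is shielded by the catalyst benzyl group, the enol-silane CH terminus of 4 adds to the Si face (C8 = R, catalyst control), and a second oxidation with loss of silicon restores the enone; C6 forms as an epimer mixture that is erased in step 5.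

Step 4
Reactants: 6 (2R)-2-[(1RS,5S)-5-methoxy-2-oxocyclohex-3-en-1-yl]propanal; 7 4-bromo-1,2-dimethoxybenzene
Product: 10 (4S,6RS)-6-[(1S,2R)-1-(3,4-dimethoxyphenyl)-1-hydroxypropan-2-yl]-4-methoxycyclohex-2-en-1-one, via 3,4-dimethoxyphenyllithium 8 (not isolated), via aryltitanium triisopropoxide 9 (not isolated)
Conditions: 7, n-BuLi, THF, −78 °C; ClTi(OiPr)3, −78 → −40 °C; then 6, −78 → −20 °C; aq. NH4Cl
Reagents that add atoms: none
Why: Bromine–lithium exchange, Li→Ti transmetalation and 1,2-addition of the non-chelating aryltitanium to the aldehyde only (the enone is left alone); Felkin–Anh control from C8, with the ring carbon as the large group, gives the 7,8-syn alcohol (C7 = S).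

Step 5
Reactants: 10 (4S,6RS)-6-[(1S,2R)-1-(3,4-dimethoxyphenyl)-1-hydroxypropan-2-yl]-4-methoxycyclohex-2-en-1-one
Product: 12 (4S,6S)-6-[(1S,2R)-1-(3,4-dimethoxyphenyl)-1-hydroxypropan-2-yl]-4-methoxy-6-(prop-2-en-1-yl)cyclohex-2-en-1-one, via dilithium alkoxide-dienolate 11 (not isolated)
Conditions: LDA (2.3 equiv), THF, −78 → −40 °C; allyl bromide, DMPU, −78 → −20 °C; aq. NH4Cl
Reagents that add atoms: allyl bromide C=CCBr
Why: Enolate alkylation of the alkoxide/dienolate dianion: both C6 epimers of 10 converge on one planar enolate and allyl bromide is expected to attack C6 anti to the pseudoaxial C4 methoxy group (1,3-induction, by analogy with 4-alkoxycyclohexenone enolates), placing allyl trans to OMe (C6 = S), while the lithium alkoxide is too poor a nucleophile at low temperature for O-allylation.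

**Compound list**
1 | 4-methoxycyclohexan-1-one | COC1CCC(=O)CC1 | starting material
2 | (4S)-4-methoxycyclohex-2-en-1-one | O=C1C=C[C@@H](OC)CC1 | intermediate
3 | lithium (5S)-5-methoxycyclohexa-1,3-dien-2-olate | CO[C@H]1CC=C(O[Li])C=C1 | intermediate
4 | {[(5S)-5-methoxycyclohexa-1,3-dien-2-yl]oxy}trimethylsilane | CO[C@H]1CC=C(O[Si](C)(C)C)C=C1 | intermediate
5 | propanal | CCC=O | starting material
6 | (2R)-2-[(1RS,5S)-5-methoxy-2-oxocyclohex-3-en-1-yl]propanal | C[C@@H](C=O)C1C[C@H](OC)C=CC1=O | intermediate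
7 | 4-bromo-1,2-dimethoxybenzene | COc1ccc(Br)cc1OC | starting material
8 | (3,4-dimethoxyphenyl)lithium | COc1ccc([Li])cc1OC | intermediate
9 | (3,4-dimethoxyphenyl)tri(propan-2-yloxy)titanium | COc1ccc(cc1OC)[Ti](OC(C)C)(OC(C)C)OC(C)C | intermediate
10 | (4S,6RS)-6-[(1S,2R)-1-(3,4-dimethoxyphenyl)-1-hydroxypropan-2-yl]-4-methoxycyclohex-2-en-1-one | C[C@@H]([C@H](O)c1ccc(OC)c(OC)c1)C1C[C@H](OC)C=CC1=O | intermediate
11 | dilithium (1S,2R)-1-(3,4-dimethoxyphenyl)-2-[(5S)-5-methoxy-2-oxidocyclohexa-1,3-dien-1-yl]propan-1-olate | C[C@@H]([C@H](O[Li])c1ccc(OC)c(OC)c1)C1=C(O[Li])C=C[C@@H](OC)C1 | intermediate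
12 | (4S,6S)-6-[(1S,2R)-1-(3,4-dimethoxyphenyl)-1-hydroxypropan-2-yl]-4-methoxy-6-(prop-2-en-1-yl)cyclohex-2-en-1-one | C=CC[C@@]1([C@@H](C)[C@H](O)c2ccc(OC)c(OC)c2)C[C@H](OC)C=CC1=O | target

**Total step count:** 5. **Longest linear sequence:** 5 (1 → 2 → 4 → 6 → 10 → 12); the aryl bromide 7 enters directly in step 4.

**Steps most likely to fail, with fallbacks**

Step 1 is the riskiest. The enone can be dehydrogenated further to 4-methoxyphenol, the γ-stereocentre can racemise through the dienamine, and the level of induction with a 4-alkoxy group is uncertain. The fallback sets out from 1 and replaces the catalytic enamine oxidation with a stoichiometric chiral-base desymmetrization. Enantioselective deprotonation with lithium (R,R)-bis(1-phenylethyl)amide (antipode as needed) and in-situ TMSCl quench in THF at −100 °C gives {[(4S)-4-methoxycyclohex-1-en-1-yl]oxy}trimethylsilane F1. Saegusa–Ito oxidation (Pd(OAc)2, O2, DMSO) then places the double bond on the silylated arm and comes back to the route at 2.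

Step 3 is an extension of the organo-SOMO enolation to a cyclic 2-silyloxydiene. CAN may oxidise the diene directly, and the α-stereocentre of the keto aldehyde can epimerise. The fallback sets out from 4 and moves the C8 stereocontrol to an iridium catalyst. Branch-selective allylic alkylation with (E)-but-2-en-1-yl methyl carbonate ([Ir(cod)Cl]2, chiral phosphoramidite, CsF/ZnF2) gives (4S,6RS)-6-[(2S)-but-3-en-2-yl]-4-methoxycyclohex-2-en-1-one F2. Ozonolysis of its terminal vinyl group only (O3, CH2Cl2/MeOH, −78 °C, then Me2S; the enone reacts much more slowly) comes back to the route at 6.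

Step 5 relies on substrate control at a quaternary centre in the presence of a free alkoxide. Facial selectivity may be modest, and γ-deprotonation or O-allylation may compete. The fallback sets out from 10 and uses catalyst control instead.
- Silylation (TBSCl, imidazole) gives (4S,6RS)-6-[(1S,2R)-1-(tert-butyldimethylsilyloxy)-1-(3,4-dimethoxyphenyl)propan-2-yl]-4-methoxycyclohex-2-en-1-one F3.
- Enolisation with KHMDS and O-acylation with allyl chloroformate gives the allyl enol carbonate, (5S)-6-[(1S,2R)-1-(tert-butyldimethylsilyloxy)-1-(3,4-dimethoxyphenyl)propan-2-yl]-5-methoxycyclohexa-1,3-dien-1-yl prop-2-en-1-yl carbonate F4 (ring numbered from the enol carbon).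
- Palladium-catalysed decarboxylative asymmetric allylic alkylation (Pd2(dba)3, t-Bu-PHOX, matched antipode) gives (4S,6S)-6-[(1S,2R)-1-(tert-butyldimethylsilyloxy)-1-(3,4-dimethoxyphenyl)propan-2-yl]-4-methoxy-6-(prop-2-en-1-yl)cyclohex-2-en-1-one F5.
- TBAF removes the silyl group and comes back to the route at 12.

**Further compounds**
F1 | step 1 | {[(4S)-4-methoxycyclohex-1-en-1-yl]oxy}trimethylsilane | C[Si](C)(C)OC1=CC[C@@H](OC)CC1
F2 | step 3 | (4S,6RS)-6-[(2S)-but-3-en-2-yl]-4-methoxycyclohex-2-en-1-one | C[C@@H](C=C)C1C[C@H](OC)C=CC1=O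
F3 | step 5 | (4S,6RS)-6-[(1S,2R)-1-(tert-butyldimethylsilyloxy)-1-(3,4-dimethoxyphenyl)propan-2-yl]-4-methoxycyclohex-2-en-1-one | C[C@@H]([C@H](O[Si](C)(C)C(C)(C)C)c1ccc(OC)c(OC)c1)C1C[C@H](OC)C=CC1=O
F4 | step 5 | (5S)-6-[(1S,2R)-1-(tert-butyldimethylsilyloxy)-1-(3,4-dimethoxyphenyl)propan-2-yl]-5-methoxycyclohexa-1,3-dien-1-yl prop-2-en-1-yl carbonate | C=CCOC(=O)OC1=C([C@@H](C)[C@H](O[Si](C)(C)C(C)(C)C)c2ccc(OC)c(OC)c2)C[C@H](OC)C=C1
F5 | step 5 | (4S,6S)-6-[(1S,2R)-1-(tert-butyldimethylsilyloxy)-1-(3,4-dimethoxyphenyl)propan-2-yl]-4-methoxy-6-(prop-2-en-1-yl)cyclohex-2-en-1-one | C=CC[C@@]1([C@@H](C)[C@H](O[Si](C)(C)C(C)(C)C)c2ccc(OC)c(OC)c2)C[C@H](OC)C=CC1=O
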